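**Plan**

1. Retrosynthesis cuts, in this order: the O8 senecioate ester; the lactone C12–O6 bond together with the ring-fusion bond C6–C7; C7–C11 (Morita–Baylis–Hillman); the Z-alkene C1=C10 (Wittig). This leaves a C1–C6 ylide from geranyl acetate and a C7–C10 keto amide from D-tartaric acid.
2. Enabling feature: in the β-hydroxy-α-methylene-γ-lactone (O6–C6–C7(OH)–C11(=C13H2)–C12=O) both atoms of the bond shared by the five- and the ten-membered ring carry oxygen, and C7 bears the methylene carbon C11. C7 can therefore be the carbonyl carbon of a 2-methylene-3-oxo ester, which two-electron reduction turns into a γ-siloxyallylchromium nucleophile that adds to a C6 enal (a cross-pinacol).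
3. Forward: the chain is joined by the Wittig reaction and the acrylate addition; one chromium-mediated operation then forms C6–C7, closing the ten-membered carbocycle first and the lactone directly after; deprotection and acylation finish.
4. Stereochemistry: C8 and C9 are bought with D-tartaric acid; C7 and C6 are set together in the key step by relay from C8 (1,3-allylic strain, chair transition state); 4E comes from geraniol, 1(10)Z from the Wittig reaction of an α-alkoxy methyl ketone.

Key step: step 11

Remark on the chemistry: atoms are numbered as in germacrane (C6 bears the lactone oxygen, C7 the tertiary hydroxyl, C8 the ester, C9 the secondary hydroxyl, C11–C13 are the methylene-lactone carbons); the target is read as the cis-fused (6S,7R,8S,9R)-1(10)Z,4E isomer.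

**Route**

Step 1
Reactants: 1 geranyl acetate [(2E)-3,7-dimethylocta-2,6-dien-1-yl acetate]
Product: 3 (2E)-6-hydroxy-3-methylhex-2-en-1-yl acetate, via aldehyde 2 (not isolated)
Conditions: O3 (1.0 equiv, Sudan Red 7B end point), CH2Cl2–MeOH, pyridine, −78 °C; then NaBH4, −78 to 0 °C
Reagents that add atoms: ozone, [O-][O+]=O
Why: Chemoselective ozonolysis of the electron-richer distal trisubstituted alkene (the 2,3-alkene is deactivated by the allylic acetate) followed by borohydride reduction in the same flask; the E-alkene of geraniol is carried over unchanged.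

Step 2
Reactants: 3 (2E)-6-hydroxy-3-methylhex-2-en-1-yl acetate
Product: 4 (2E)-6-iodo-3-methylhex-2-en-1-yl acetate
Conditions: I2, PPh3, imidazole, CH2Cl2, 0 °C
Reagents that add atoms: iodine, [I][I]
Why: Appel-type iodination of the primary alcohol (SN2 on the alkoxyphosphonium ion), which leaves the allylic acetate untouched.

Step 3
Reactants: 4 (2E)-6-iodo-3-methylhex-2-en-1-yl acetate
Product: 5 [(4E)-6-(acetyloxy)-4-methylhex-4-en-1-yl]triphenylphosphonium iodide
Conditions: PPh3, MeCN, reflux
Reagents that add atoms: triphenylphosphine, c1ccc(cc1)P(c1ccccc1)c1ccccc1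
Why: SN2 quaternisation of triphenylphosphine by the unhindered primary iodide.

Step 4
Reactants: 5 [(4E)-6-(acetyloxy)-4-methylhex-4-en-1-yl]triphenylphosphonium iodide
Product: 6 [(4E)-6-hydroxy-4-methylhex-4-en-1-yl]triphenylphosphonium iodide
Conditions: K2CO3 (0.2 equiv), MeOH, 0 °C to rt
Reagents that add atoms: none
Why: Base-catalysed transesterification frees the allylic alcohol, so that no protecting group has to be carried at O6; the phosphonium salt should tolerate catalytic carbonate in methanol.

Step 5
Reactants: 7 dimethyl (4S,5S)-2,2-dimethyl-1,3-dioxolane-4,5-dicarboxylate (dimethyl 2,3-O-isopropylidene-D-tartrate)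
Product: 8 (4S,5S)-N4,N4,N5,N5,2,2-hexamethyl-1,3-dioxolane-4,5-dicarboxamide
Conditions: Me2NH (2 M in MeOH, excess), rt, 48 h
Reagents that add atoms: dimethylamine, CNC
Why: Aminolysis of the two α-alkoxy-activated methyl esters; the trans-dioxolane is the thermodynamic isomer, so C8 and C9 are not at risk.

Step 6
Reactants: 8 (4S,5S)-N4,N4,N5,N5,2,2-hexamethyl-1,3-dioxolane-4,5-dicarboxamide
Product: 9 (4S,5S)-5-acetyl-N,N,2,2-tetramethyl-1,3-dioxolane-4-carboxamide
Conditions: MeMgBr (1.5 equiv), THF, −15 to 0 °C; aq NH4Cl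
Reagents that add atoms: methylmagnesium bromide, C[Mg]Br
Why: Grignard addition to a tartaric bis(dimethylamide) acetonide should stop at the γ-oxo amide, because the chelated magnesium hemiaminal masks the first carbonyl until work-up and deactivates the second amide; C2 symmetry makes the two amides equivalent.

Step 7
Reactants: 6 [(4E)-6-hydroxy-4-methylhex-4-en-1-yl]triphenylphosphonium iodide, 9 (4S,5S)-5-acetyl-N,N,2,2-tetramethyl-1,3-dioxolane-4-carboxamide
Product: 11 (4S,5R)-5-[(2Z,6E)-8-hydroxy-6-methylocta-2,6-dien-2-yl]-N,N,2,2-tetramethyl-1,3-dioxolane-4-carboxamide, via ylide 10 (not isolated)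
Conditions: 6 (1.6 equiv), KN(SiMe3)2 (3.2 equiv), THF, −78 °C; then 9, −78 °C to rt
Reagents that add atoms: none
Why: Wittig olefination of an α-alkoxy methyl ketone with a non-stabilised ylide, a combination known to give the Z-trisubstituted alkene (ylide chain cis to the alkoxy-bearing carbon, here C2 cis to C9); the second equivalent of base holds the hydroxyl as its alkoxide and the dimethylamide is inert.

Step 8
Reactants: 11 (4S,5R)-5-[(2Z,6E)-8-hydroxy-6-methylocta-2,6-dien-2-yl]-N,N,2,2-tetramethyl-1,3-dioxolane-4-carboxamide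
Product: 12 (4S,5R)-5-[(2Z,6E)-8-hydroxy-6-methylocta-2,6-dien-2-yl]-2,2-dimethyl-1,3-dioxolane-4-carbaldehyde
Conditions: Cp2Zr(H)Cl (2.5 equiv), THF, rt, 30 min; silica gel
Reagents that add atoms: none
Why: Chemoselective reduction of a tertiary amide to the aldehyde by hydrozirconation of the carbonyl, whose zirconated hemiaminal collapses only on work-up (no over-reduction); one equivalent is consumed by the hydroxyl and the trisubstituted alkenes should not be hydrozirconated.

Step 9
Reactants: 12 (4S,5R)-5-[(2Z,6E)-8-hydroxy-6-methylocta-2,6-dien-2-yl]-2,2-dimethyl-1,3-dioxolane-4-carbaldehyde, 13 methyl acrylate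
Product: 14 methyl 2-{hydroxy[(4R,5R)-5-[(2Z,6E)-8-hydroxy-6-methylocta-2,6-dien-2-yl]-2,2-dimethyl-1,3-dioxolan-4-yl]methyl}prop-2-enoate (both C7 epimers)
Conditions: 13 (10 equiv), DABCO (1 equiv), MeOH, rt, 3–5 d
Reagents that add atoms: none
Why: Morita–Baylis–Hillman reaction of an inductively activated α-alkoxy aldehyde installs C11, C12 and C13 in one step; the new carbinol C7 may form as a mixture because it is oxidised in the next step, and C8 stays trans to C9 on the dioxolane (thermodynamic isomer).

Step 10
Reactants: 14 methyl 2-{hydroxy[(4R,5R)-5-[(2Z,6E)-8-hydroxy-6-methylocta-2,6-dien-2-yl]-2,2-dimethyl-1,3-dioxolan-4-yl]methyl}prop-2-enoate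
Product: 15 methyl 2-{[(4S,5R)-2,2-dimethyl-5-[(2Z,6E)-6-methyl-8-oxoocta-2,6-dien-2-yl]-1,3-dioxolan-4-yl]carbonyl}prop-2-enoate
Conditions: Dess–Martin periodinane (3 equiv), CH2Cl2, 0 °C to rt; filtered through a short silica pad and used at once
Reagents that add atoms: none
Why: Dess–Martin oxidation of both allylic alcohols sets the oxidation level for the key step (primary allylic alcohol to the E-enal, Morita–Baylis–Hillman carbinol to the 2-methylene-3-oxo ester); immediate use should limit hetero-Diels–Alder dimerisation of the doubly activated alkene.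

Step 11
Reactants: 15 methyl 2-{[(4S,5R)-2,2-dimethyl-5-[(2Z,6E)-6-methyl-8-oxoocta-2,6-dien-2-yl]-1,3-dioxolan-4-yl]carbonyl}prop-2-enoate
Product: 18 (6S,7R,8S,9R)-7-hydroxy-8,9-(isopropylidenedioxy)germacra-1(10)Z,4E,11(13)-trien-12,6-olide, via allylchromium 16 (not isolated), via hydroxy ester 17 (not isolated)
Conditions: CrCl2 (8 equiv), Me3SiCl (3 equiv), THF–DMF 20:1, 25 °C, 15 added over 10 h by syringe pump (final 0.002 M); then 1 M aq citric acid, THF, 25 °C
Reagents that add atoms: none
Why: Proposed new method: Me3SiCl-assisted single-electron transfer from divalent chromium to the 2-methylene-3-oxo ester (C13=C11–C7=O) gives a γ-siloxyallyl radical that a second CrCl2 captures at C13 as allylchromium 16, which adds through its γ-carbon C7 to the C6 aldehyde in a six-membered chair transition state to give 17 after hydrolysis, and the acid work-up cleaves the silyl ether and lets O6 lactonise onto C12. The closest known reaction type is the CrCl2/R3SiCl cross-pinacol-type coupling of α,β-unsaturated ketones with aldehydes through γ-siloxyallylchromium reagents, backed by Nozaki–Hiyama–Kishi-type macrocyclisations of 2-(alkoxycarbonyl)allylchromium reagents onto aldehydes; new are the intramolecular ten-ring setting and a 2-acyl acrylate as the reducible partner. The carbocycle closes by 10-exo-trig addition of C7 to the aldehyde carbon C6, the lactone by 5-exo-trig acyl substitution of O6 at the ester carbon C12. C7 is controlled by C8: with C8–H eclipsing the C7=C11 bond to avoid 1,3-allylic strain with C13H2, the aldehyde, tethered through C9, attacks the face anti to the C8–O bond, which gives 7R. C6 is controlled by the chair with C5 equatorial and the siloxy group trans to the CH2Cr carbon, which places O6 and O7 anti and gives the cis-fused lactone with 6S. The step needs reduction of the keto-enoate before the enal (secured by its much lower reduction potential), γ- rather than α-attack (normal for allylchromium reagents), the siloxy-cis-to-ester geometry of 16 (expected from reduction of the U-shaped chelated 1,3-dicarbonyl, the branched C8 group turned away from the ester), ring closure rather than oligomerisation (high dilution, the Z-alkene C1=C10 bends the chain) and no reductive 1,4-elimination at C8 (the acetonide oxygen is a poor leaving group).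

Step 12
Reactants: 18 (6S,7R,8S,9R)-7-hydroxy-8,9-(isopropylidenedioxy)germacra-1(10)Z,4E,11(13)-trien-12,6-olide
Product: 19 (6S,7S,8S,9R)-7,8,9-trihydroxygermacra-1(10)Z,4E,11(13)-trien-12,6-olide (same geometry at C7; the descriptor changes with the priorities)
Conditions: AcOH–H2O 4:1, rt to 35 °C
Reagents that add atoms: none
Why: Weak-acid hydrolysis of the strained trans-fused dioxolane, kept mild so that neither transannular cyclisation of the 1(10),4-diene nor allylic ionisation at C9 should set in.

Step 13
Reactants: 19 (6S,7S,8S,9R)-7,8,9-trihydroxygermacra-1(10)Z,4E,11(13)-trien-12,6-olide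
Product: 20 (6S,7S,8S,9R)-7,8-dihydroxy-9-(triethylsilyloxy)germacra-1(10)Z,4E,11(13)-trien-12,6-olide
Conditions: Et3SiCl (1.1 equiv), imidazole, CH2Cl2–DMF, −40 °C
Reagents that add atoms: chlorotriethylsilane, CC[Si](Cl)(CC)CC
Why: Kinetic monosilylation should take the least hindered secondary hydroxyl, the allylic O9 next to sp2 C10, because O8 is neopentyl-like beside the quaternary C7 and the tertiary O7 hydroxyl does not react.

Step 14
Reactants: 20 (6S,7S,8S,9R)-7,8-dihydroxy-9-(triethylsilyloxy)germacra-1(10)Z,4E,11(13)-trien-12,6-olide, 21 3-methylbut-2-enoic acid (senecioic acid)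
Product: 22 (6S,7R,8S,9R)-7-hydroxy-8-[(3-methylbut-2-enoyl)oxy]-9-(triethylsilyloxy)germacra-1(10)Z,4E,11(13)-trien-12,6-olide
Conditions: 21 (4 equiv), DCC (4 equiv), DMAP (1 equiv), CH2Cl2, rt
Reagents that add atoms: none
Why: Steglich esterification of the only free secondary hydroxyl; the free acid with a carbodiimide avoids the vinylketene pathway that deconjugates senecioyl chloride, and the tertiary hydroxyl should not be acylated.

Step 15
Reactants: 22 (6S,7R,8S,9R)-7-hydroxy-8-[(3-methylbut-2-enoyl)oxy]-9-(triethylsilyloxy)germacra-1(10)Z,4E,11(13)-trien-12,6-olide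
Product: 23 CNP0255427.1, (6S,7R,8S,9R)-7,9-dihydroxy-8-[(3-methylbut-2-enoyl)oxy]germacra-1(10)Z,4E,11(13)-trien-12,6-olide
Conditions: HF·pyridine, THF–pyridine, 0 °C
Reagents that add atoms: none
Why: Fluoride cleavage of the secondary triethylsilyl ether under buffered, weakly acidic conditions, which should avoid base-induced O8 to O9 acyl migration and conjugate addition to the methylene lactone.

**Compound list**

1 | geranyl acetate, (2E)-3,7-dimethylocta-2,6-dien-1-yl acetate | CC(=O)OC/C=C(\C)CCC=C(C)C | starting material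
2 | (2E)-3-methyl-6-oxohex-2-en-1-yl acetate | CC(=O)OC/C=C(\C)CCC=O | intermediate
3 | (2E)-6-hydroxy-3-methylhex-2-en-1-yl acetate | CC(=O)OC/C=C(\C)CCCO | intermediate
4 | (2E)-6-iodo-3-methylhex-2-en-1-yl acetate | CC(=O)OC/C=C(\C)CCCI | intermediate
5 | [(4E)-6-(acetyloxy)-4-methylhex-4-en-1-yl]triphenylphosphonium iodide | CC(=O)OC/C=C(\C)CCC[P+](c1ccccc1)(c1ccccc1)c1ccccc1.[I-] | intermediate
6 | [(4E)-6-hydroxy-4-methylhex-4-en-1-yl]triphenylphosphonium iodide | OC/C=C(\C)CCC[P+](c1ccccc1)(c1ccccc1)c1ccccc1.[I-] | intermediate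
7 | dimethyl (4S,5S)-2,2-dimethyl-1,3-dioxolane-4,5-dicarboxylate | COC(=O)[C@@H](OC1(C)C)[C@H](O1)C(=O)OC | starting material
8 | (4S,5S)-N4,N4,N5,N5,2,2-hexamethyl-1,3-dioxolane-4,5-dicarboxamide | CN(C)C(=O)[C@@H](OC1(C)C)[C@H](O1)C(=O)N(C)C | intermediate
9 | (4S,5S)-5-acetyl-N,N,2,2-tetramethyl-1,3-dioxolane-4-carboxamide | CC(=O)[C@@H](OC1(C)C)[C@H](O1)C(=O)N(C)C | intermediate
10 | potassium (2E)-3-methyl-6-(triphenyl-λ5-phosphanylidene)hex-2-en-1-olate (alkoxide ylide) | [K+].[O-]C/C=C(\C)CCC=P(c1ccccc1)(c1ccccc1)c1ccccc1 | intermediate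
11 | (4S,5R)-5-[(2Z,6E)-8-hydroxy-6-methylocta-2,6-dien-2-yl]-N,N,2,2-tetramethyl-1,3-dioxolane-4-carboxamide | OC/C=C(\C)CC/C=C(/C)[C@@H](OC1(C)C)[C@H](O1)C(=O)N(C)C | intermediate
12 | (4S,5R)-5-[(2Z,6E)-8-hydroxy-6-methylocta-2,6-dien-2-yl]-2,2-dimethyl-1,3-dioxolane-4-carbaldehyde | OC/C=C(\C)CC/C=C(/C)[C@@H](OC1(C)C)[C@H](O1)C=O | intermediate
13 | methyl acrylate | C=CC(=O)OC | starting material
14 | methyl 2-{hydroxy[(4R,5R)-5-[(2Z,6E)-8-hydroxy-6-methylocta-2,6-dien-2-yl]-2,2-dimethyl-1,3-dioxolan-4-yl]methyl}prop-2-enoate (C7 epimers) | OC/C=C(\C)CC/C=C(/C)[C@@H](OC1(C)C)[C@H](O1)C(O)C(=C)C(=O)OC | intermediate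
15 | methyl 2-{[(4S,5R)-2,2-dimethyl-5-[(2Z,6E)-6-methyl-8-oxoocta-2,6-dien-2-yl]-1,3-dioxolan-4-yl]carbonyl}prop-2-enoate | O=C/C=C(\C)CC/C=C(/C)[C@@H](OC1(C)C)[C@H](O1)C(=O)C(=C)C(=O)OC | intermediate
16 | methyl (2E)-2-[(dichlorochromio)methyl]-3-[(4S,5R)-2,2-dimethyl-5-[(2Z,6E)-6-methyl-8-oxoocta-2,6-dien-2-yl]-1,3-dioxolan-4-yl]-3-(trimethylsilyloxy)prop-2-enoate (siloxy cis to the ester; solvent ligands on chromium omitted) | O=C/C=C(\C)CC/C=C(/C)[C@@H](OC1(C)C)[C@H](O1)/C(O[Si](C)(C)C)=C(\C[Cr](Cl)Cl)C(=O)OC | intermediate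
17 | methyl (6S,7R,8S,9R)-6-hydroxy-8,9-(isopropylidenedioxy)-7-(trimethylsilyloxy)germacra-1(10)Z,4E,11(13)-trien-12-oate | COC(=O)C(=C)[C@@]1(O[Si](C)(C)C)[C@@H](O)/C=C(\C)CC/C=C(/C)[C@@H](OC2(C)C)[C@@H]1O2 | intermediate
18 | (6S,7R,8S,9R)-7-hydroxy-8,9-(isopropylidenedioxy)germacra-1(10)Z,4E,11(13)-trien-12,6-olide | C=C1C(=O)O[C@H]2/C=C(\C)CC/C=C(/C)[C@@H](OC3(C)C)[C@H](O3)[C@@]12O | intermediate
19 | (6S,7S,8S,9R)-7,8,9-trihydroxygermacra-1(10)Z,4E,11(13)-trien-12,6-olide | C=C1C(=O)O[C@H]2/C=C(\C)CC/C=C(/C)[C@@H](O)[C@H](O)[C@@]12O | intermediate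
20 | (6S,7S,8S,9R)-7,8-dihydroxy-9-(triethylsilyloxy)germacra-1(10)Z,4E,11(13)-trien-12,6-olide | C=C1C(=O)O[C@H]2/C=C(\C)CC/C=C(/C)[C@@H](O[Si](CC)(CC)CC)[C@H](O)[C@@]12O | intermediate
21 | 3-methylbut-2-enoic acid | CC(C)=CC(=O)O | starting material
22 | (6S,7R,8S,9R)-7-hydroxy-8-[(3-methylbut-2-enoyl)oxy]-9-(triethylsilyloxy)germacra-1(10)Z,4E,11(13)-trien-12,6-olide | C=C1C(=O)O[C@H]2/C=C(\C)CC/C=C(/C)[C@@H](O[Si](CC)(CC)CC)[C@H](OC(=O)C=C(C)C)[C@@]12O | intermediate
23 | CNP0255427.1, (3aR,4S,5R,6Z,10E,11aS)-3a,5-dihydroxy-6,10-dimethyl-3-methylidene-2-oxo-2,3,3a,4,5,8,9,11a-octahydrocyclodeca[b]furan-4-yl 3-methylbut-2-enoate | C=C1C(=O)O[C@H]2/C=C(\C)CC/C=C(/C)[C@@H](O)[C@H](OC(=O)C=C(C)C)[C@@]12O | target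

**Count and risks**

Total steps: 15. Longest linear sequence: 13 (steps 1–4 and 7–15).

Steps most likely to fail:

1. Step 11 (proposed new method). Electron transfer may end in plain conjugate reduction of the keto-enoate. The allylchromium may also form, or equilibrate, with the siloxy group cis to the CH2Cr carbon, which would lead to the trans-fused lactone. Intermolecular coupling may outrun ring closure. Fallback with known reaction classes: it sets out from 15. Conjugate addition of Me3SiBr (CH2Cl2, −78 °C), a known reaction of enones, fixes the enol ether before any metal is present and should give methyl (2E)-2-(bromomethyl)-3-[(4S,5R)-2,2-dimethyl-5-[(2Z,6E)-6-methyl-8-oxoocta-2,6-dien-2-yl]-1,3-dioxolan-4-yl]-3-(trimethylsilyloxy)prop-2-enoate F1, whose double-bond geometry can be assigned before the ring is closed. Oxidative addition of CrCl2 to this allylic bromide under classical Nozaki–Hiyama–Kishi-type Barbier macrocyclisation conditions (THF, high dilution), followed by the same citric acid work-up, comes back to the route at 18.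

2. Step 13. Poor discrimination between the O8 and O9 hydroxyls, or silyl migration between them, would give mixtures of silyl ethers and then of esters. Fallback: it sets out from 19. Exhaustive Steglich acylation of both secondary hydroxyls with 21 should give (6S,7R,8S,9R)-7-hydroxy-8,9-bis[(3-methylbut-2-enoyl)oxy]germacra-1(10)Z,4E,11(13)-trien-12,6-olide F2. A lipase (a serine hydrolase such as Candida antarctica lipase B, n-butanol, tert-butyl methyl ether, 40 °C) is then expected to remove the ester at the more exposed allylic O9 by regioselective alcoholysis. This comes back to the route at 23 and bypasses 20 and 22.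

3. Step 9. The slow amine-catalysed addition to a hindered α-branched aldehyde may leave time for β-elimination of the acetonide oxygen, for decomposition of the aldehyde, or for oxa-Michael addition of the free allylic alcohol to the acrylate. Fallback: it sets out from 12. Hydroalumination of methyl propiolate with iBu2AlH and N-methylmorpholine N-oxide (THF, 0 °C) gives the preformed acrylate α-anion equivalent [1-(methoxycarbonyl)ethenyl]bis(2-methylpropyl)aluminium F3, which should add to 12 within hours at 0 °C (one extra equivalent for the hydroxyl) and comes back to the route at 14.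

Further compounds
F1 | step 11 | methyl (2E)-2-(bromomethyl)-3-[(4S,5R)-2,2-dimethyl-5-[(2Z,6E)-6-methyl-8-oxoocta-2,6-dien-2-yl]-1,3-dioxolan-4-yl]-3-(trimethylsilyloxy)prop-2-enoate | O=C/C=C(\C)CC/C=C(/C)[C@@H](OC1(C)C)[C@H](O1)/C(O[Si](C)(C)C)=C(\CBr)C(=O)OC
F2 | step 13 | (6S,7R,8S,9R)-7-hydroxy-8,9-bis[(3-methylbut-2-enoyl)oxy]germacra-1(10)Z,4E,11(13)-trien-12,6-olide | C=C1C(=O)O[C@H]2/C=C(\C)CC/C=C(/C)[C@@H](OC(=O)C=C(C)C)[C@H](OC(=O)C=C(C)C)[C@@]12O
F3 | step 9 | [1-(methoxycarbonyl)ethenyl]bis(2-methylpropyl)aluminium | C=C(C(=O)OC)[Al](CC(C)C)CC(C)C
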